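**Retrosynthetic overview** (carotenoid numbering: C5 = O‑bearing quaternary ring carbon, C6 = ring‑fusion sp2 carbon, C7/C8 = the two carbons that become dihydrofuran C3/C2)

1. C40 ⇒ C15 phosphonium salt 12 (non‑hydroxylated end) + C10 dialdehyde 13 + C15 phosphonium salt 29 (hydroxylated end): two Wittig olefinations (C11=C12, then C11′=C12′), then desilylation.
2. Hydroxylated hexahydrobenzofuran (O1–C2–C3=C3a–C7a, i.e. O–C8–C7=C6–C5) ⇒ ethynyl oxirane 25 + alkenylboronate 3. A one‑pot Rh syn‑SN2′ alkenylation / Au 5‑endo closure enlarges the oxirane (O, C5, C6) by the two alkyne carbons (C7, C8) while forming the C8–C9 bond and the C8 stereocentre.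
3. Enabling feature: the ring oxygen sits on the quaternary, methyl‑bearing C5 (C7a) next to the ring‑fusion sp2 carbon C6 (C3a), and C8 (C2) is a CH allylic to both C6=C7 and C9=C10. The ring is therefore a closed α‑hydroxyallene C5(OH)–C6=C7=C8, which is the SN2′ product of a 6‑ethynyl‑5,6‑oxirane that already carries the C5–O stereocentre.
4. The non‑hydroxylated dihydrofuran comes from the same oxirane logic with the stereocomplementary Pd anti‑SN2′ coupling (5,8‑cis instead of 5,8‑trans). Both oxiranes come from Sharpless epoxidation of β‑cyclogeraniols (from β‑cyclocitral; from ketoisophorone by asymmetric transfer hydrogenation), the ethynyl groups from Ohira–Bestmann homologation.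
5. Ring order: both carbocycles are bought; oxirane A (step 4) → dihydrofuran A (step 8); oxirane B (step 17) → dihydrofuran B (step 20).

Key step: step 20

Remark: the (R,R)‑TsDPEN catalyst in step 12 is assumed to give the 4R carbinol by the usual CH/π model (the mirror‑image catalyst is used if the sense is opposite), and the Wittig products are taken as all‑E after the thermal equilibration built into the conditions.

**Route**

Step 1
Reactants: 1 ethyl but‑2‑ynoate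
Product: 2 ethyl (2Z)‑3‑(4,4,5,5‑tetramethyl‑1,3,2‑dioxaborolan‑2‑yl)but‑2‑enoate
Conditions: B2pin2 (1.1 equiv), CuCl (3 mol %), Xantphos (3 mol %), NaOt‑Bu (6 mol %), MeOH (2 equiv), THF, rt
Reagents that add atoms: bis(pinacolato)diboron (CC1(C)OB(OC1(C)C)B1OC(C)(C)C(C)(C)O1)
Why: Copper‑catalysed β‑borylation of an alkynoate adds Cu–B syn across the triple bond with boron at the β‑carbon, and protonation by MeOH leaves Bpin trans to the ester (Z).

Step 2
Reactants: 2 ethyl (2Z)‑3‑(pinacolboryl)but‑2‑enoate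
Product: 3 (2Z)‑3‑(4,4,5,5‑tetramethyl‑1,3,2‑dioxaborolan‑2‑yl)but‑2‑en‑1‑ol
Conditions: DIBAL‑H (2.2 equiv), CH2Cl2, −78 °C; Rochelle salt work‑up
Reagents that add atoms: none
Why: DIBAL‑H reduction of the conjugated ester to the allylic alcohol at low temperature should leave the pinacol boronate and the alkene geometry intact.

Step 3
Reactants: 4 β‑cyclocitral
Product: 5 β‑cyclogeraniol
Conditions: NaBH4, MeOH, 0 °C
Reagents that add atoms: none
Why: Borohydride 1,2‑reduction of the hindered, β,β‑disubstituted enal gives the allylic alcohol without conjugate reduction.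

Step 4
Reactants: 5 β‑cyclogeraniol
Product: 6 [(1R,6R)‑2,2,6‑trimethyl‑7‑oxabicyclo[4.1.0]heptan‑1‑yl]methanol
Conditions: Ti(Oi‑Pr)4 (1.0 equiv), D‑(−)‑diethyl tartrate (1.2 equiv), t‑BuOOH (2 equiv, anhydrous), 4 Å MS, CH2Cl2, −20 °C
Reagents that add atoms: tert‑butyl hydroperoxide (CC(C)(C)OO)
Why: Sharpless asymmetric epoxidation of the tetrasubstituted allylic alcohol; the titanium‑bound D‑(−)‑tartrate delivers oxygen to one face and sets both oxirane centres (5R in carotenoid numbering) by reagent control.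

Step 5
Reactants: 6 epoxy alcohol
Product: 7 (1S,6R)‑2,2,6‑trimethyl‑7‑oxabicyclo[4.1.0]heptane‑1‑carbaldehyde
Conditions: Dess–Martin periodinane, NaHCO3, CH2Cl2, 0 °C → rt
Reagents that add atoms: none
Why: Dess–Martin oxidation of the primary alcohol under buffered conditions; the aldehyde has no α‑hydrogen and cannot epimerise.

Step 6
Reactants: 7 epoxy aldehyde
Product: 8 (1R,6R)‑1‑ethynyl‑2,2,6‑trimethyl‑7‑oxabicyclo[4.1.0]heptane
Conditions: dimethyl (1‑diazo‑2‑oxopropyl)phosphonate (1.5 equiv), K2CO3 (2 equiv), MeOH, 0 °C → rt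
Reagents that add atoms: Ohira–Bestmann reagent (COP(=O)(OC)C(=[N+]=[N-])C(C)=O)
Why: Ohira–Bestmann (Seyferth–Gilbert) homologation: the diazomethylphosphonate anion formed in situ adds to the non‑enolisable aldehyde, phosphate is lost and the alkylidene carbene rearranges by 1,2‑H shift to the terminal alkyne without touching the oxirane.

Step 7
Reactants: 8 ethynyl oxirane A; 3 (2Z)‑3‑(pinacolboryl)but‑2‑en‑1‑ol
Product: 9 (1R)‑2‑[(Ra,3E)‑5‑hydroxy‑3‑methylpenta‑1,3‑dien‑1‑ylidene]‑1,3,3‑trimethylcyclohexan‑1‑ol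
Conditions: Pd(PPh3)4 (5 mol %), 3 (1.3 equiv), THF/H2O 10:1, 50 °C
Reagents that add atoms: none
Why: Pd‑catalysed coupling of a propargylic oxirane with an organoboron reagent: anti‑SN2′ oxidative addition gives a σ‑allenyl‑Pd alkoxide that transmetalates the boronate, and reductive elimination with retention puts C9 anti to the departing oxygen (centre‑to‑axis transfer, Ra allene).

Step 8
Reactants: 9 allenol A
Product: 10 (2E)‑3‑[(2S,7aR)‑4,4,7a‑trimethyl‑2,4,5,6,7,7a‑hexahydro‑1‑benzofuran‑2‑yl]but‑2‑en‑1‑ol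
Conditions: Ph3PAuNTf2 (2 mol %), THF, 0 °C → rt
Reagents that add atoms: none
Why: Gold‑catalysed 5‑endo cycloisomerisation of an α‑hydroxyallene with axis‑to‑centre chirality transfer; the anti‑derived allene places the side chain cis to the C5 methyl group (8S), and the primary OH cannot reach C8 across the E double bond.

Step 9
Reactants: 10 dihydrofuran alcohol A
Product: 11 (2S,7aR)‑2‑[(2E)‑4‑bromobut‑2‑en‑2‑yl]‑4,4,7a‑trimethyl‑2,4,5,6,7,7a‑hexahydro‑1‑benzofuran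
Conditions: CBr4, PPh3, 2,6‑lutidine, CH2Cl2, −30 → 0 °C
Reagents that add atoms: carbon tetrabromide (BrC(Br)(Br)Br)
Why: Appel bromination of the primary allylic alcohol under buffered, non‑acidic conditions, so the doubly allylic C8–O bond is not ionised.

Step 10
Reactants: 11 allylic bromide A
Product: 12 {(2E)‑3‑[(2S,7aR)‑4,4,7a‑trimethyl‑2,4,5,6,7,7a‑hexahydro‑1‑benzofuran‑2‑yl]but‑2‑en‑1‑yl}triphenylphosphonium bromide
Conditions: PPh3 (1.2 equiv), EtOAc, rt, dark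
Reagents that add atoms: triphenylphosphine (c1ccc(cc1)P(c1ccccc1)c1ccccc1)
Why: SN2 quaternisation of the primary allylic bromide by triphenylphosphine under neutral conditions.

Step 11
Reactants: 12 phosphonium bromide A; 13 (2E,4E,6E)‑2,7‑dimethylocta‑2,4,6‑trienedial
Product: 15 (5R,8S)‑5,8‑epoxy‑5,8‑dihydro‑12′‑apo‑β‑caroten‑12′‑al (all‑E), via phosphonium ylide 14 (not isolated)
Conditions: 13 (3 equiv), 1,2‑epoxybutane/EtOH 1:1, reflux, Ar, dark
Reagents that add atoms: none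
Why: Wittig olefination in which the epoxide scavenges HBr, so the semistabilised ylide forms slowly in the presence of excess dialdehyde (mono‑olefination) and the heating equilibrates the new C11=C12 bond to E.

Step 12
Reactants: 16 ketoisophorone (2,6,6‑trimethylcyclohex‑2‑ene‑1,4‑dione)
Product: 17 (4R)‑4‑hydroxy‑2,6,6‑trimethylcyclohex‑2‑en‑1‑one
Conditions: RuCl[(R,R)‑TsDPEN](p‑cymene) (1 mol %), i‑PrOH, rt
Reagents that add atoms: none
Why: Noyori asymmetric transfer hydrogenation should reduce only the less hindered C4 carbonyl (C1 is flanked by a quaternary carbon and a methyl‑bearing sp2 carbon), the catalyst fixing the carbinol configuration that becomes C3 of the target.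

Step 13
Reactants: 17 (4R)‑hydroxy enone
Product: 18 (4R)‑4‑(tert‑butyldimethylsilyloxy)‑2,6,6‑trimethylcyclohex‑2‑en‑1‑one
Conditions: TBSCl, imidazole, DMF, rt
Reagents that add atoms: tert‑butyldimethylsilyl chloride (CC(C)(C)[Si](C)(C)Cl)
Why: Standard silylation of the secondary alcohol, protecting it until the last step.

Step 14
Reactants: 18 silyloxy enone
Product: 20 (4S)‑4‑(tert‑butyldimethylsilyloxy)‑2,6,6‑trimethylcyclohex‑1‑en‑1‑yl trifluoromethanesulfonate, via lithium enolate 19 (not isolated)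
Conditions: L‑Selectride (1.1 equiv), THF, −78 °C; then PhNTf2 (1.2 equiv), −78 → 0 °C
Reagents that add atoms: N‑phenylbis(trifluoromethanesulfonimide) (O=S(=O)(N(c1ccccc1)S(=O)(=O)C(F)(F)F)C(F)(F)F)
Why: Reductive enol triflation: conjugate hydride addition to the β‑unsubstituted enone (1,2‑attack blocked by α,α′‑substitution) gives the C5=C6 enolate regiospecifically, which is trapped on oxygen; the silyloxy centre is untouched (its descriptor changes only through CIP priorities).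

Step 15
Reactants: 20 enol triflate
Product: 21 methyl (4S)‑4‑(tert‑butyldimethylsilyloxy)‑2,6,6‑trimethylcyclohex‑1‑ene‑1‑carboxylate
Conditions: Pd(OAc)2 (5 mol %), PPh3 (10 mol %), CO (1 atm), Et3N, MeOH/DMF, 40 °C
Reagents that add atoms: carbon monoxide ([C-]#[O+]); methanol (CO)
Why: Palladium‑catalysed methoxycarbonylation of the vinyl triflate (oxidative addition, CO insertion, methanolysis) installs the C7 carbon on C6.

Step 16
Reactants: 21 methyl ester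
Product: 22 [(4S)‑4‑(tert‑butyldimethylsilyloxy)‑2,6,6‑trimethylcyclohex‑1‑en‑1‑yl]methanol
Conditions: DIBAL‑H (2.5 equiv), CH2Cl2, −78 → 0 °C
Reagents that add atoms: none
Why: DIBAL‑H reduction of the hindered conjugated ester to the allylic alcohol; the silyl ether is stable.

Step 17
Reactants: 22 allylic alcohol B
Product: 23 [(1S,4R,6S)‑4‑(tert‑butyldimethylsilyloxy)‑2,2,6‑trimethyl‑7‑oxabicyclo[4.1.0]heptan‑1‑yl]methanol
Conditions: Ti(Oi‑Pr)4 (1.0 equiv), L‑(+)‑diethyl tartrate (1.2 equiv), t‑BuOOH (2 equiv), 4 Å MS, CH2Cl2, −20 °C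
Reagents that add atoms: tert‑butyl hydroperoxide (CC(C)(C)OO)
Why: Sharpless asymmetric epoxidation; L‑(+)‑tartrate delivers oxygen to the face anti to the silyloxy group and sets both oxirane centres (5S) by reagent control.

Step 18
Reactants: 23 epoxy alcohol B
Product: 24 (1R,4R,6S)‑4‑(tert‑butyldimethylsilyloxy)‑2,2,6‑trimethyl‑7‑oxabicyclo[4.1.0]heptane‑1‑carbaldehyde
Conditions: Dess–Martin periodinane, NaHCO3, CH2Cl2, 0 °C → rt
Reagents that add atoms: none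
Why: Buffered Dess–Martin oxidation to the non‑enolisable epoxy aldehyde.

Step 19
Reactants: 24 epoxy aldehyde B
Product: 25 tert‑butyl{[(1S,4R,6S)‑1‑ethynyl‑2,2,6‑trimethyl‑7‑oxabicyclo[4.1.0]heptan‑4‑yl]oxy}dimethylsilane
Conditions: dimethyl (1‑diazo‑2‑oxopropyl)phosphonate (1.5 equiv), K2CO3 (2 equiv), MeOH, 0 °C → rt
Reagents that add atoms: Ohira–Bestmann reagent (COP(=O)(OC)C(=[N+]=[N-])C(C)=O)
Why: Ohira–Bestmann homologation of the aldehyde to the terminal alkyne, as in step 6.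

Step 20
Reactants: 25 ethynyl oxirane B; 3 (2Z)‑3‑(pinacolboryl)but‑2‑en‑1‑ol
Product: 27 (2E)‑3‑[(2S,6R,7aS)‑6‑(tert‑butyldimethylsilyloxy)‑4,4,7a‑trimethyl‑2,4,5,6,7,7a‑hexahydro‑1‑benzofuran‑2‑yl]but‑2‑en‑1‑ol, via allenol 26 (not isolated)
Conditions: [Rh(OH)(cod)]2 (2.5 mol %), 3 (1.3 equiv), 1,4‑dioxane/H2O 10:1, rt → 40 °C; then Ph3PAuNTf2 (5 mol %), same flask, rt
Reagents that add atoms: none
Why: Proposed new method: the alkenyl group of 3 is transferred to Rh(I)–OH and adds syn across the terminal alkyne of 25 with Rh at the oxirane‑bearing carbon (oxygen‑directed, alkenyl to the unhindered CH terminus), and syn β‑oxygen elimination opens the oxirane C6–O bond to give α‑allenol 26 with C9 on the face of the departing oxygen; the closest known reaction type is the Rh‑catalysed syn‑SN2′ arylation of internal alkynyl oxiranes with arylboronic acids, extended here to an alkenylboronate and a terminal alkyne and run in one flask with the known gold‑catalysed cycloisomerisation of α‑hydroxyallenes. Au(I) then activates the C7=C8 π‑bond and the C5 hydroxyl closes the dihydrofuran in a 5‑endo mode (anti‑oxyauration, protodeauration), so the O–C5–C6 three‑membered ring has grown by the two former alkyne carbons. The only new stereocentre, C8, is controlled by the C5–O centre of the oxirane: centre‑to‑axis transfer in the syn‑SN2′ step and axis‑to‑centre transfer in the closure place the side chain trans to the C5 methyl group (8S), the opposite relative configuration to the anti route of steps 7–8. The step needs syn over anti elimination (inherent to the insertion/β‑elimination manifold), O‑ over C‑cyclisation of the vinylallene (a Nazarov‑type closure would have to make a spiro quaternary C6 between two fully substituted carbons) and retention of the E C9=C10 geometry (fixed in 3; the primary OH cannot reach C8 across the E double bond).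

Step 21
Reactants: 27 dihydrofuran alcohol B
Product: 28 tert‑butyl{[(2S,6R,7aS)‑2‑[(2E)‑4‑bromobut‑2‑en‑2‑yl]‑4,4,7a‑trimethyl‑2,4,5,6,7,7a‑hexahydro‑1‑benzofuran‑6‑yl]oxy}dimethylsilane
Conditions: CBr4, PPh3, 2,6‑lutidine, CH2Cl2, −30 → 0 °C
Reagents that add atoms: carbon tetrabromide (BrC(Br)(Br)Br)
Why: Buffered Appel bromination of the primary allylic alcohol, as in step 9.

Step 22
Reactants: 28 allylic bromide B
Product: 29 {(2E)‑3‑[(2S,6R,7aS)‑6‑(tert‑butyldimethylsilyloxy)‑4,4,7a‑trimethyl‑2,4,5,6,7,7a‑hexahydro‑1‑benzofuran‑2‑yl]but‑2‑en‑1‑yl}triphenylphosphonium bromide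
Conditions: PPh3 (1.2 equiv), EtOAc, rt, dark
Reagents that add atoms: triphenylphosphine (c1ccc(cc1)P(c1ccccc1)c1ccccc1)
Why: SN2 quaternisation of the primary allylic bromide, as in step 10.

Step 23
Reactants: 29 phosphonium bromide B; 15 C25 apo‑aldehyde
Product: 31 (3R,5S,8S,5′R,8′S)‑3‑(tert‑butyldimethylsilyloxy)‑5,8:5′,8′‑diepoxy‑5,8,5′,8′‑tetrahydro‑β,β‑carotene (all‑E), via phosphonium ylide 30 (not isolated)
Conditions: 1,2‑epoxybutane/EtOH 1:1, reflux, Ar, dark; then heptane, 80 °C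
Reagents that add atoms: none
Why: Second Wittig olefination under the same neutral HBr‑scavenging conditions forms C11′=C12′, and heating equilibrates it to E; neither C8 nor C8′ is acidic enough to be touched.

Step 24
Reactants: 31 silyl‑protected C40 carotenoid
Product: 32 (3R,5S,8S,5′R,8′S)‑5,8:5′,8′‑diepoxy‑5,8,5′,8′‑tetrahydro‑β,β‑caroten‑3‑ol (target)
Conditions: TBAF (3 equiv), THF, rt, Ar, dark
Reagents that add atoms: none
Why: Fluoride cleavage of the secondary silyl ether under non‑acidic conditions, which the acid‑labile furanoid C8 centres and the polyene should tolerate.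

**Compound list**

1 | ethyl but‑2‑ynoate | CC#CC(=O)OCC | starting material
2 | ethyl (2Z)‑3‑(4,4,5,5‑tetramethyl‑1,3,2‑dioxaborolan‑2‑yl)but‑2‑enoate | CCOC(=O)/C=C(\C)B1OC(C)(C)C(C)(C)O1 | intermediate
3 | (2Z)‑3‑(4,4,5,5‑tetramethyl‑1,3,2‑dioxaborolan‑2‑yl)but‑2‑en‑1‑ol | OC/C=C(\C)B1OC(C)(C)C(C)(C)O1 | intermediate
4 | β‑cyclocitral (2,6,6‑trimethylcyclohex‑1‑ene‑1‑carbaldehyde) | CC1=C(C=O)C(C)(C)CCC1 | starting material
5 | β‑cyclogeraniol ((2,6,6‑trimethylcyclohex‑1‑en‑1‑yl)methanol) | CC1=C(CO)C(C)(C)CCC1 | intermediate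
6 | [(1R,6R)‑2,2,6‑trimethyl‑7‑oxabicyclo[4.1.0]heptan‑1‑yl]methanol | OC[C@]12C(C)(C)CCC[C@@]1(C)O2 | intermediate
7 | (1S,6R)‑2,2,6‑trimethyl‑7‑oxabicyclo[4.1.0]heptane‑1‑carbaldehyde | O=C[C@]12C(C)(C)CCC[C@@]1(C)O2 | intermediate
8 | (1R,6R)‑1‑ethynyl‑2,2,6‑trimethyl‑7‑oxabicyclo[4.1.0]heptane | C#C[C@]12C(C)(C)CCC[C@@]1(C)O2 | intermediate
9 | (1R)‑2‑[(Ra,3E)‑5‑hydroxy‑3‑methylpenta‑1,3‑dien‑1‑ylidene]‑1,3,3‑trimethylcyclohexan‑1‑ol | OC/C=C(\C)C=[C@@]=C1C(C)(C)CCC[C@@]1(C)O | intermediate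
10 | (2E)‑3‑[(2S,7aR)‑4,4,7a‑trimethyl‑2,4,5,6,7,7a‑hexahydro‑1‑benzofuran‑2‑yl]but‑2‑en‑1‑ol | OC/C=C(\C)[C@@H]1C=C2C(C)(C)CCC[C@@]2(C)O1 | intermediate
11 | (2S,7aR)‑2‑[(2E)‑4‑bromobut‑2‑en‑2‑yl]‑4,4,7a‑trimethyl‑2,4,5,6,7,7a‑hexahydro‑1‑benzofuran | BrC/C=C(\C)[C@@H]1C=C2C(C)(C)CCC[C@@]2(C)O1 | intermediate
12 | {(2E)‑3‑[(2S,7aR)‑4,4,7a‑trimethyl‑2,4,5,6,7,7a‑hexahydro‑1‑benzofuran‑2‑yl]but‑2‑en‑1‑yl}triphenylphosphonium bromide | [Br-].C(/C=C(\C)[C@@H]1C=C2C(C)(C)CCC[C@@]2(C)O1)[P+](c1ccccc1)(c1ccccc1)c1ccccc1 | intermediate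
13 | (2E,4E,6E)‑2,7‑dimethylocta‑2,4,6‑trienedial | O=C/C(C)=C/C=C/C=C(C)/C=O | starting material
14 | phosphonium ylide of 12 | [CH-](/C=C(\C)[C@@H]1C=C2C(C)(C)CCC[C@@]2(C)O1)[P+](c1ccccc1)(c1ccccc1)c1ccccc1 | intermediate
15 | (5R,8S)‑5,8‑epoxy‑5,8‑dihydro‑12′‑apo‑β‑caroten‑12′‑al (all‑E) | CC(/C=C/C=C(\C)[C@@H]1C=C2C(C)(C)CCC[C@@]2(C)O1)=C\C=C\C=C(C)\C=O | intermediate
16 | ketoisophorone (2,6,6‑trimethylcyclohex‑2‑ene‑1,4‑dione) | CC1=CC(=O)CC(C)(C)C1=O | starting material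
17 | (4R)‑4‑hydroxy‑2,6,6‑trimethylcyclohex‑2‑en‑1‑one | CC1=C[C@H](O)CC(C)(C)C1=O | intermediate
18 | (4R)‑4‑(tert‑butyldimethylsilyloxy)‑2,6,6‑trimethylcyclohex‑2‑en‑1‑one | CC1=C[C@H](O[Si](C)(C)C(C)(C)C)CC(C)(C)C1=O | intermediate
19 | lithium (4S)‑4‑(tert‑butyldimethylsilyloxy)‑2,6,6‑trimethylcyclohex‑1‑en‑1‑olate | [Li+].[O-]C1=C(C)C[C@H](O[Si](C)(C)C(C)(C)C)CC1(C)C | intermediate
20 | (4S)‑4‑(tert‑butyldimethylsilyloxy)‑2,6,6‑trimethylcyclohex‑1‑en‑1‑yl trifluoromethanesulfonate | O=S(=O)(OC1=C(C)C[C@H](O[Si](C)(C)C(C)(C)C)CC1(C)C)C(F)(F)F | intermediate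
21 | methyl (4S)‑4‑(tert‑butyldimethylsilyloxy)‑2,6,6‑trimethylcyclohex‑1‑ene‑1‑carboxylate | COC(=O)C1=C(C)C[C@H](O[Si](C)(C)C(C)(C)C)CC1(C)C | intermediate
22 | [(4S)‑4‑(tert‑butyldimethylsilyloxy)‑2,6,6‑trimethylcyclohex‑1‑en‑1‑yl]methanol | OCC1=C(C)C[C@H](O[Si](C)(C)C(C)(C)C)CC1(C)C | intermediate
23 | [(1S,4R,6S)‑4‑(tert‑butyldimethylsilyloxy)‑2,2,6‑trimethyl‑7‑oxabicyclo[4.1.0]heptan‑1‑yl]methanol | OC[C@@]12C(C)(C)C[C@@H](O[Si](C)(C)C(C)(C)C)C[C@]1(C)O2 | intermediate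
24 | (1R,4R,6S)‑4‑(tert‑butyldimethylsilyloxy)‑2,2,6‑trimethyl‑7‑oxabicyclo[4.1.0]heptane‑1‑carbaldehyde | O=C[C@@]12C(C)(C)C[C@@H](O[Si](C)(C)C(C)(C)C)C[C@]1(C)O2 | intermediate
25 | tert‑butyl{[(1S,4R,6S)‑1‑ethynyl‑2,2,6‑trimethyl‑7‑oxabicyclo[4.1.0]heptan‑4‑yl]oxy}dimethylsilane | C#C[C@@]12C(C)(C)C[C@@H](O[Si](C)(C)C(C)(C)C)C[C@]1(C)O2 | intermediate
26 | (1S,5R)‑5‑(tert‑butyldimethylsilyloxy)‑2‑[(Ra,3E)‑5‑hydroxy‑3‑methylpenta‑1,3‑dien‑1‑ylidene]‑1,3,3‑trimethylcyclohexan‑1‑ol | OC/C=C(\C)C=[C@@]=C1C(C)(C)C[C@@H](O[Si](C)(C)C(C)(C)C)C[C@]1(C)O | intermediate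
27 | (2E)‑3‑[(2S,6R,7aS)‑6‑(tert‑butyldimethylsilyloxy)‑4,4,7a‑trimethyl‑2,4,5,6,7,7a‑hexahydro‑1‑benzofuran‑2‑yl]but‑2‑en‑1‑ol | OC/C=C(\C)[C@@H]1C=C2C(C)(C)C[C@@H](O[Si](C)(C)C(C)(C)C)C[C@]2(C)O1 | intermediate
28 | tert‑butyl{[(2S,6R,7aS)‑2‑[(2E)‑4‑bromobut‑2‑en‑2‑yl]‑4,4,7a‑trimethyl‑2,4,5,6,7,7a‑hexahydro‑1‑benzofuran‑6‑yl]oxy}dimethylsilane | BrC/C=C(\C)[C@@H]1C=C2C(C)(C)C[C@@H](O[Si](C)(C)C(C)(C)C)C[C@]2(C)O1 | intermediate
29 | {(2E)‑3‑[(2S,6R,7aS)‑6‑(tert‑butyldimethylsilyloxy)‑4,4,7a‑trimethyl‑2,4,5,6,7,7a‑hexahydro‑1‑benzofuran‑2‑yl]but‑2‑en‑1‑yl}triphenylphosphonium bromide | [Br-].C(/C=C(\C)[C@@H]1C=C2C(C)(C)C[C@@H](O[Si](C)(C)C(C)(C)C)C[C@]2(C)O1)[P+](c1ccccc1)(c1ccccc1)c1ccccc1 | intermediate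
30 | phosphonium ylide of 29 | [CH-](/C=C(\C)[C@@H]1C=C2C(C)(C)C[C@@H](O[Si](C)(C)C(C)(C)C)C[C@]2(C)O1)[P+](c1ccccc1)(c1ccccc1)c1ccccc1 | intermediate
31 | (3R,5S,8S,5′R,8′S)‑3‑(tert‑butyldimethylsilyloxy)‑5,8:5′,8′‑diepoxy‑5,8,5′,8′‑tetrahydro‑β,β‑carotene | CC(/C=C/C=C(\C)[C@@H]1C=C2C(C)(C)CCC[C@@]2(C)O1)=C\C=C\C=C(C)\C=C\C=C(/C)[C@@H]1C=C2C(C)(C)C[C@@H](O[Si](C)(C)C(C)(C)C)C[C@]2(C)O1 | intermediate
32 | (3R,5S,8S,5′R,8′S)‑5,8:5′,8′‑diepoxy‑5,8,5′,8′‑tetrahydro‑β,β‑caroten‑3‑ol | CC(/C=C/C=C(\C)[C@@H]1C=C2C(C)(C)CCC[C@@]2(C)O1)=C\C=C\C=C(C)\C=C\C=C(/C)[C@@H]1C=C2C(C)(C)C[C@@H](O)C[C@]2(C)O1 | target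

**Totals**

Total step count: 24. Longest linear sequence: 13 steps (16 → 32, steps 12–24).

**Steps most likely to fail**

Step 20 (proposed new method). What may go wrong: rhodium acetylide formation and oligomerisation at the terminal alkyne instead of carbometalation, anti‑ rather than syn‑elimination, or gold‑induced loss of configuration at the doubly allylic C8. The fallback uses known chemistry, sets out from 24 and comes back at 27. Aldehyde 24 is condensed with the lithium anion of triethyl 3‑methyl‑4‑phosphonocrotonate (Horner–Wadsworth–Emmons, THF, −78 → 0 °C) to give ethyl (2E,4E)‑5‑[(1R,4R,6S)‑4‑(tert‑butyldimethylsilyloxy)‑2,2,6‑trimethyl‑7‑oxabicyclo[4.1.0]heptan‑1‑yl]‑3‑methylpenta‑2,4‑dienoate F1. DIBAL‑H reduction gives the epoxy dienol (2E,4E)‑5‑[(1R,4R,6S)‑4‑(tert‑butyldimethylsilyloxy)‑2,2,6‑trimethyl‑7‑oxabicyclo[4.1.0]heptan‑1‑yl]‑3‑methylpenta‑2,4‑dien‑1‑ol F2. A trace of acid (PPTS or very dilute HCl in CHCl3, 0 °C) then triggers the classical vinyl‑oxirane to furanoid rearrangement. This still enlarges the same oxirane by C7 and C8 but without control at C8, so 27 should form together with its C8 epimer, (2E)‑3‑[(2R,6R,7aS)‑6‑(tert‑butyldimethylsilyloxy)‑4,4,7a‑trimethyl‑2,4,5,6,7,7a‑hexahydro‑1‑benzofuran‑2‑yl]but‑2‑en‑1‑ol F3. The epimers are separated by chromatography, F3 is resubmitted to the acid to re‑equilibrate, and the route continues from 27.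

Step 7. What may go wrong: erosion of the anti‑SN2′ course (partial syn delivery or coupling at the propargylic position) and protodeboronation of 3 before transmetalation. The fallback sets out from 8 and comes back at 9. Sonogashira coupling of 8 with (E)‑3‑iodobut‑2‑en‑1‑ol (PdCl2(PPh3)2, CuI, i‑Pr2NH) gives (2E)‑3‑methyl‑5‑[(1R,6R)‑2,2,6‑trimethyl‑7‑oxabicyclo[4.1.0]heptan‑1‑yl]pent‑2‑en‑4‑yn‑1‑ol F4. DIBAL‑H (CH2Cl2, 0 °C) then performs the SN2′ reduction of the alkynyl oxirane, with hydride expected to be delivered from aluminium bound to the oxirane oxygen (syn), which leaves the chain anti to that oxygen and gives the same allenol 9.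

Step 23. What may go wrong: ring‑opening 1,4‑elimination of the ring oxygen from the γ‑alkoxy allyl ylide 30 before it meets the aldehyde, and incomplete E selectivity at C11′=C12′. The fallback reverses the polarity of the olefination, sets out from 27 and 15 and comes back at 31. Alcohol 27 is oxidised with MnO2 to (2E)‑3‑[(2S,6R,7aS)‑6‑(tert‑butyldimethylsilyloxy)‑4,4,7a‑trimethyl‑2,4,5,6,7,7a‑hexahydro‑1‑benzofuran‑2‑yl]but‑2‑enal F5. Aldehyde 15 is reduced with NaBH4 to (5R,8S)‑5,8‑epoxy‑5,8‑dihydro‑12′‑apo‑β‑caroten‑12′‑ol F6, converted by buffered Appel bromination into the 12′‑bromide F7 and then with PPh3 into the C25 triphenylphosphonium bromide F8. The ylide of F8 (NaOMe, CH2Cl2/MeOH, 0 °C), which lies on the polyene far from either ring oxygen, is condensed with F5 to give 31.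

**Further compounds**

F1 | step 20 | ethyl (2E,4E)‑5‑[(1R,4R,6S)‑4‑(tert‑butyldimethylsilyloxy)‑2,2,6‑trimethyl‑7‑oxabicyclo[4.1.0]heptan‑1‑yl]‑3‑methylpenta‑2,4‑dienoate | CCOC(=O)/C=C(C)/C=C/[C@@]12C(C)(C)C[C@@H](O[Si](C)(C)C(C)(C)C)C[C@]1(C)O2
F2 | step 20 | (2E,4E)‑5‑[(1R,4R,6S)‑4‑(tert‑butyldimethylsilyloxy)‑2,2,6‑trimethyl‑7‑oxabicyclo[4.1.0]heptan‑1‑yl]‑3‑methylpenta‑2,4‑dien‑1‑ol | OC/C=C(C)/C=C/[C@@]12C(C)(C)C[C@@H](O[Si](C)(C)C(C)(C)C)C[C@]1(C)O2
F3 | step 20 | (2E)‑3‑[(2R,6R,7aS)‑6‑(tert‑butyldimethylsilyloxy)‑4,4,7a‑trimethyl‑2,4,5,6,7,7a‑hexahydro‑1‑benzofuran‑2‑yl]but‑2‑en‑1‑ol | OC/C=C(\C)[C@H]1C=C2C(C)(C)C[C@@H](O[Si](C)(C)C(C)(C)C)C[C@]2(C)O1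
F4 | step 7 | (2E)‑3‑methyl‑5‑[(1R,6R)‑2,2,6‑trimethyl‑7‑oxabicyclo[4.1.0]heptan‑1‑yl]pent‑2‑en‑4‑yn‑1‑ol | OC/C=C(\C)C#C[C@]12C(C)(C)CCC[C@@]1(C)O2
F5 | step 23 | (2E)‑3‑[(2S,6R,7aS)‑6‑(tert‑butyldimethylsilyloxy)‑4,4,7a‑trimethyl‑2,4,5,6,7,7a‑hexahydro‑1‑benzofuran‑2‑yl]but‑2‑enal | O=C/C=C(\C)[C@@H]1C=C2C(C)(C)C[C@@H](O[Si](C)(C)C(C)(C)C)C[C@]2(C)O1
F6 | step 23 | (5R,8S)‑5,8‑epoxy‑5,8‑dihydro‑12′‑apo‑β‑caroten‑12′‑ol | CC(/C=C/C=C(\C)[C@@H]1C=C2C(C)(C)CCC[C@@]2(C)O1)=C\C=C\C=C(C)\CO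
F7 | step 23 | (5R,8S)‑12′‑bromo‑5,8‑epoxy‑5,8‑dihydro‑12′‑apo‑β‑carotene | CC(/C=C/C=C(\C)[C@@H]1C=C2C(C)(C)CCC[C@@]2(C)O1)=C\C=C\C=C(C)\CBr
F8 | step 23 | [(5R,8S)‑5,8‑epoxy‑5,8‑dihydro‑12′‑apo‑β‑caroten‑12′‑yl]triphenylphosphonium bromide | [Br-].CC(/C=C/C=C(\C)[C@@H]1C=C2C(C)(C)CCC[C@@]2(C)O1)=C\C=C\C=C(C)\C[P+](c1ccccc1)(c1ccccc1)c1ccccc1
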